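I start from the late end. Solid reagent dissolves into partner, partner turns each substrate into the product of its own hand, a catalyst flips substrate between the hands, and impurity turns up to 3.6 µM of that catalyst into spent catalyst. The charge of solid reagent, 0.400 mM, equals the two substrates together, 0.400 mM. So at the late end both hands can go to product. But how late is that? Dissolution runs at most at the coefficient 0.267 s⁻¹ times the solubility 0.18 mM, which is 0.0481 mM s⁻¹, so the whole charge needs at least 8.32 s, longer than the time asked.

common to all: left-handed substrate 0.20 mM; solid reagent 0.400 mM; racemization catalyst 15 µM; impurity 3.6 µM; right-handed substrate 0.20 mM; time 1.2 s
- alpha: at −10 °C until 0.80 s, from then on at 20 °C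
- eta: temperature −10 °C
- theta: temperature 5 °C
- delta: temperature 20 °C

- the flask that comes out highest in excess of left-handed product over right-handed product, or "all alike" when all lie within 1.5 percentage points (alpha / eta / theta / delta / all alike)
- excess of left-handed product over right-handed product at the end, alpha
- excess of left-handed product over right-handed product at the end, eta
- excess of left-handed product over right-handed product at the end, theta
- excess of left-handed product over right-handed product at the end, delta

- partner is single-handed; left-handed substrate and right-handed substrate are mirror images of each other, charged as a racemate, each of them at the stated concentration
- as a solid, counted per litre of solution: solid reagent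
- the constants hold at 5 °C; other temperatures follow from the activation energies
- at the start none of the solid reagent is in solution
- an excess is below zero if the other one leads
- the handed part of partner does not stay in what it makes, so the products of the two hands are mirror images too

    solid reagent ⇌ partner, rate k1*(cs1 - [partner]) while solid is left; crystals form when [partner] > cs1 (cs1 = 0.18 mM, k1 = 0.267 s⁻¹)
    partner + left-handed substrate → left-handed product (k2 = 18200 L mol⁻¹ s⁻¹, Ea2 = 27.0 kJ mol⁻¹)
    left-handed substrate + racemization catalyst ⇌ right-handed substrate + racemization catalyst, rate k3*[racemization catalyst]*[left-handed substrate] forward; the back reaction follows from the equilibrium constant (k3 = 14200 L mol⁻¹ s⁻¹, Ea3 = 20.0 kJ mol⁻¹)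
    partner + right-handed substrate → right-handed product (k4 = 2610 L mol⁻¹ s⁻¹, Ea4 = 35.0 kJ mol⁻¹)
    racemization catalyst + impurity → spent catalyst (k5 = 6.12 × 10⁶ L mol⁻¹ s⁻¹, Ea5 = 12.0 kJ mol⁻¹)
    (constants at 5 °C)

By the asked time at most 0.0577 mM of partner has come, less than the substrates offer, so I reckon from the early end. There both substrates stand equal and meet the same c(partner), so that concentration cancels. The products form in the ratio of the two rate constants, the selectivity factor s, which is 6.97 at 5 °C. The excess is then s minus one over s plus one, here 74.9%. The right-hand step has the higher activation energy, so s is 8.49 at −10 °C and 5.84 at 20 °C. Those give 78.9% and 70.8%.

I doubt this. The level c(left-handed substrate) drains, and s acts on its mean. Now I join the ends. In delta the left hand takes the share s over s plus one of the ceiling, so by this reckoning it loses 24.6% of its charge. Its mean level is lower by a part of that, which I take as the loss over two. The drained s is 5.12, and the excess 67.3%. The same step gives 76.2% for eta and 71.8% for theta. Alpha I place between eta and delta, and I commit to no closer figure.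

Does the flipping refill the left hand? In delta the catalyst left after impurity, 11.4 µM at worst, relaxes the difference between the hands with a time constant of 1.98 s. That is longer than the run, though not by a wide margin, so I drop it as a first guess.

The forecast names eta as highest, with 77.8% for eta, 73% for theta, 68.7% for delta and 71.8% for alpha. Its grounds are the left/right rate ratio, “trimmed slightly by depletion of the left-handed substrate”. For delta it stands 1.4 percentage points above my figure.

The simulation gives eta, with 77.7% for eta, 73.2% for theta, 68.8% for delta and 71.9% for alpha.

The forecast stands, and delta's 68.8% lies between my drained 67.3% and undrained 70.8%, with s at 5.84. The early end holds because the low solubility of partner rations the supply: delta gives 68.8% with it and 32.3% in the run without it. A later reading is what would part from the forecast's delta figure: the excess in delta has moved by 5 points at 4.50 s.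

Delta run at 35 °C has s of 4.98, which drains to 4.38 and an excess of 62.8%. The simulation gives 64.5%.

The constants used here are made up.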